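A direct plan would condense the acetophenone A1 (2,4-bis-MOM ether of 3-(2-methylbut-3-en-2-yl)phloroacetophenone, 6-OH free) with the vanillin MOM ether A2 to the 2′-hydroxychalcone A3, would epoxidise A3 enantioselectively to the trans-epoxide A4, and would close ring C by attack of the 2′-OH on the benzylic epoxide carbon before deprotection. Its weakest steps would be:
- the preparation of A1 with its two ortho oxygens told apart, since only the one para to the tertiary allyl group may become O1;
- the asymmetric epoxidation of a twisted, electron-rich 2′,6′-dioxygenated chalcone, on which nucleophilic epoxidation catalysts lose rate and selectivity;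
- the O1–C2 closure, a substitution at a benzylic carbon para to oxygen that would drift to an SN1 course (cis/trans mixtures) under acid that also endangers the 1,1-dimethylallyl group.

The route would rest on the C2–C1′ bond. Ring B would be delivered as an arylboronic acid to C2 of a flat, achiral 6-(1,1-dimethylallyl)chromone by rhodium-catalysed enantioface-selective 1,4-addition, which would turn the pyranone into ring C and set C2; C3–OH would then be relayed from C2. The step exploits that C2 is the β-carbon of the vinylogous ester O1–C2=C3–C4=O, so O1–C2 exists before C2 becomes stereogenic: no chalcone, no epoxide and no substitution at a benzylic stereocentre are needed. Since ring C is closed first, O5 has C6 as its only free ortho carbon, and a Claisen shift from O5 fixes the 6-position without differentiating phenols.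

Key step: step 7

Remark: 5,7-dihydroxy-4H-chromen-4-one (1) is taken as purchased; the facial sense in step 7 is assigned by analogy with cyclohex-2-enone and would be checked on the parent chromone, the (R)-ligand being used if it proved opposite.

**Step 1**
Reactants: 1 5,7-dihydroxy-4H-chromen-4-one
Product: 2 5-hydroxy-7-(methoxymethoxy)-4H-chromen-4-one
Conditions: MOMCl (1.1 equiv), K2CO3 (1.5 equiv), acetone, 0 °C to rt
Reagents that add atoms: chloromethyl methyl ether (MOMCl), COCCl
Why: Williamson-type O-alkylation: the 7-OH is the acidic, vinylogous-acid hydroxyl para to C4=O whereas the 5-OH is tied up in the hydrogen bond to C4=O, so one equivalent of the chloromethyl ether under mild carbonate conditions should etherify O7 alone.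

**Step 2**
Reactants: 2 5-hydroxy-7-(methoxymethoxy)-4H-chromen-4-one; 3 1-bromo-3-methylbut-2-ene (prenyl bromide)
Product: 4 7-(methoxymethoxy)-5-(3-methylbut-2-enyloxy)-4H-chromen-4-one
Conditions: K2CO3 (3 equiv), 3 (1.5 equiv), DMF, 50 °C
Reagents that add atoms: none
Why: Williamson etherification (SN2 at the primary allylic carbon): with excess carbonate in DMF the chelate of the 5-OH is broken and its phenoxide, a vinylogous carboxylate with little carbon nucleophilicity at C6 or C8, should be O-alkylated.

**Step 3**
Reactants: 4 7-(methoxymethoxy)-5-(3-methylbut-2-enyloxy)-4H-chromen-4-one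
Product: 6 5-hydroxy-7-(methoxymethoxy)-6-(2-methylbut-3-en-2-yl)-4H-chromen-4-one, via ortho-dienone 5 (not isolated)
Conditions: N,N-diethylaniline, 200 °C (sealed tube), argon, 1 h
Reagents that add atoms: none
Why: Aromatic Claisen rearrangement: the [3,3] shift from O5 can only reach C6 because the other ortho position is the ring-fusion carbon C4a, it delivers the allyl unit through its tertiary terminus, and the amine solvent (no Lewis acid present) should enolise dienone 5 to the chelated phenol 6 before a Cope shift towards C8 can compete; no stereocentre remains.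

**Step 4**
Reactants: 6 5-hydroxy-7-(methoxymethoxy)-6-(2-methylbut-3-en-2-yl)-4H-chromen-4-one
Product: 7 5,7-bis(methoxymethoxy)-6-(2-methylbut-3-en-2-yl)-4H-chromen-4-one
Conditions: NaH (1.5 equiv), MOMCl (2 equiv), DMF, 0 °C to rt
Reagents that add atoms: chloromethyl methyl ether (MOMCl), COCCl
Why: Williamson-type O-alkylation: the sodium phenoxide formed irreversibly by NaH should be alkylated by the small, very reactive chloromethyl ether even though O5 lies between the quaternary carbon and the peri carbonyl group, and the chromone has no other acidic site.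

**Step 5**
Reactants: 8 4-bromo-2-methoxyphenol
Product: 9 4-bromo-2-methoxy-1-(methoxymethoxy)benzene
Conditions: MOMCl (1.2 equiv), K2CO3 (2 equiv), acetone, rt
Reagents that add atoms: chloromethyl methyl ether (MOMCl), COCCl
Why: Williamson-type O-alkylation of the only phenol to the MOM acetal, chosen so that all three phenol protecting groups fall together in the last step.

**Step 6**
Reactants: 9 4-bromo-2-methoxy-1-(methoxymethoxy)benzene
Product: 10 [3-methoxy-4-(methoxymethoxy)phenyl]boronic acid
Conditions: n-BuLi (1.1 equiv), THF, –78 °C; B(OiPr)3 (1.5 equiv), –78 °C to rt; aq NH4Cl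
Reagents that add atoms: triisopropyl borate, CC(C)OB(OC(C)C)OC(C)C (the boron atom); water, O (the two hydroxyl groups on boron)
Why: Bromine–lithium exchange followed by borylation: the exchange at –78 °C is much faster than ortho-lithiation beside the acetal, and hydrolysis of the boronate at about pH 6 should free the boronic acid without touching the MOM ether.

**Step 7**
Reactants: 7 5,7-bis(methoxymethoxy)-6-(2-methylbut-3-en-2-yl)-4H-chromen-4-one; 10 [3-methoxy-4-(methoxymethoxy)phenyl]boronic acid
Product: 11 (2S)-5,7-bis(methoxymethoxy)-2-[3-methoxy-4-(methoxymethoxy)phenyl]-6-(2-methylbut-3-en-2-yl)chroman-4-one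
Conditions: [Rh(OH)(cod)]2 (cod = cycloocta-1,5-diene, 2.5 mol%), (S)-(6,6′-dimethoxybiphenyl-2,2′-diyl)bis[bis(3,4,5-trifluorophenyl)phosphine] (5.5 mol%), 10 (3 equiv), toluene/H2O (10:1), 30 °C
Reagents that add atoms: none
Why: Hayashi–Miyaura reaction (rhodium-catalysed asymmetric 1,4-addition of an arylboronic acid), a reaction type established for chromones as a route to 2-arylchroman-4-ones: the hydroxo complex of monovalent rhodium takes the aryl group from boron, the C2=C3 bond of 7 inserts into the Rh–aryl bond with the aryl group going to C2, and water hydrolyses the resulting oxa-π-allyl rhodium enolate to ketone 11 with return of Rh–OH. No ring is closed; the only new bond is C2–C1′, and it converts the flat pyranone into ring C. The C2 stereocentre is controlled by the axially chiral bisphosphine, which leaves one enantioface of the coordinated C2=C3 bond open to migratory insertion; by analogy with cyclohex-2-enone the (S)-ligand should place the aryl group on the face that gives 2S. The step needs 1,4- over 1,2-addition and an inert side-chain alkene, which the preference of aryl–rhodium species for conjugated acceptors and the neopentyl, non-conjugated position of the vinyl group (on a quaternary carbon, so it cannot isomerise either) should secure. The electron-poor phosphine should make the catalyst active enough for the electron-rich 5,7-dialkoxychromone at 30 °C without added base, so that 11 is not racemised by retro-oxa-Michael ring opening, and the excess of 10 covers protodeboronation.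

**Step 8**
Reactants: 11 (2S)-5,7-bis(methoxymethoxy)-2-[3-methoxy-4-(methoxymethoxy)phenyl]-6-(2-methylbut-3-en-2-yl)chroman-4-one
Product: 14 (2R,3R)-3-hydroxy-5,7-bis(methoxymethoxy)-2-[3-methoxy-4-(methoxymethoxy)phenyl]-6-(2-methylbut-3-en-2-yl)chroman-4-one, via enol silane 12 (not isolated), via silyloxy epoxide 13 (not isolated)
Conditions: LiHMDS (1.3 equiv), TMSCl (1.5 equiv, present from the start), THF, –78 °C; DMDO (1.1 equiv, in acetone), CH2Cl2, –78 to –30 °C; 10% aq citric acid, THF, 0 °C
Reagents that add atoms: dimethyldioxirane (DMDO), CC1(C)OO1 (the oxygen atom at C3); chlorotrimethylsilane, C[Si](C)(C)Cl (its Me3Si group stands in 12 and 13 only)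
Why: Rubottom oxidation: deprotonation at C3 under internal quench should trap the enolate as enol silane 12 before it can expel the phenoxide O1 (the ring opening that would racemise C2), dimethyldioxirane should epoxidise the electron-rich C3=C4 bond, far faster than the monosubstituted alkene, from the face anti to the C2 aryl group, and hydrolysis of epoxide 13 should give the ketol with the new C3 stereocentre R, that is 2,3-trans, which is also the more stable diequatorial arrangement.

**Step 9**
Reactants: 14 (2R,3R)-3-hydroxy-5,7-bis(methoxymethoxy)-2-[3-methoxy-4-(methoxymethoxy)phenyl]-6-(2-methylbut-3-en-2-yl)chroman-4-one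
Product: 15 (2R,3R)-3,5,7-trihydroxy-2-(4-hydroxy-3-methoxyphenyl)-6-(2-methylbut-3-en-2-yl)chroman-4-one (target)
Conditions: HCl (1.25 M in MeOH), rt to 40 °C
Reagents that add atoms: none
Why: Acid-catalysed acetal cleavage (transacetalisation to dimethoxymethane) of the three aryl MOM ethers under conditions too mild to protonate the monosubstituted alkene or to open ring C, so that the 1,1-dimethylallyl group and the 2,3-trans stereocentres should be kept.

**Compound list**
1 | 5,7-dihydroxy-4H-chromen-4-one | O=c1ccoc2cc(O)cc(O)c12 | starting material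
2 | 5-hydroxy-7-(methoxymethoxy)-4H-chromen-4-one | O=c1ccoc2cc(OCOC)cc(O)c12 | intermediate
3 | 1-bromo-3-methylbut-2-ene (prenyl bromide) | CC(C)=CCBr | starting material
4 | 7-(methoxymethoxy)-5-(3-methylbut-2-enyloxy)-4H-chromen-4-one | O=c1ccoc2cc(OCOC)cc(OCC=C(C)C)c12 | intermediate
5 | 7-(methoxymethoxy)-6-(2-methylbut-3-en-2-yl)-4H-chromene-4,5(6H)-dione (racemic ortho-dienone, not isolated) | C=CC(C)(C)C1C(=O)C2=C(C=C1OCOC)OC=CC2=O | intermediate
6 | 5-hydroxy-7-(methoxymethoxy)-6-(2-methylbut-3-en-2-yl)-4H-chromen-4-one | O=c1ccoc2cc(OCOC)c(C(C)(C)C=C)c(O)c12 | intermediate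
7 | 5,7-bis(methoxymethoxy)-6-(2-methylbut-3-en-2-yl)-4H-chromen-4-one | O=c1ccoc2cc(OCOC)c(C(C)(C)C=C)c(OCOC)c12 | intermediate
8 | 4-bromo-2-methoxyphenol | COc1cc(Br)ccc1O | starting material
9 | 4-bromo-2-methoxy-1-(methoxymethoxy)benzene | COCOc1ccc(Br)cc1OC | intermediate
10 | [3-methoxy-4-(methoxymethoxy)phenyl]boronic acid | COCOc1ccc(B(O)O)cc1OC | intermediate
11 | (2S)-5,7-bis(methoxymethoxy)-2-[3-methoxy-4-(methoxymethoxy)phenyl]-6-(2-methylbut-3-en-2-yl)chroman-4-one | C=CC(C)(C)c1c(OCOC)cc2c(c1OCOC)C(=O)C[C@@H](c1ccc(OCOC)c(OC)c1)O2 | intermediate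
12 | (2S)-5,7-bis(methoxymethoxy)-2-[3-methoxy-4-(methoxymethoxy)phenyl]-6-(2-methylbut-3-en-2-yl)-4-(trimethylsilyloxy)-2H-chromene (not isolated) | C=CC(C)(C)c1c(OCOC)cc2c(c1OCOC)C(O[Si](C)(C)C)=C[C@@H](c1ccc(OCOC)c(OC)c1)O2 | intermediate
13 | (2R,3R,4R)-3,4-epoxy-5,7-bis(methoxymethoxy)-2-[3-methoxy-4-(methoxymethoxy)phenyl]-6-(2-methylbut-3-en-2-yl)-4-(trimethylsilyloxy)chromane, oxirane oxygen trans to the C2 aryl group (not isolated) | C=CC(C)(C)c1c(OCOC)cc2c(c1OCOC)[C@]3(O[Si](C)(C)C)O[C@@H]3[C@@H](c1ccc(OCOC)c(OC)c1)O2 | intermediate
14 | (2R,3R)-3-hydroxy-5,7-bis(methoxymethoxy)-2-[3-methoxy-4-(methoxymethoxy)phenyl]-6-(2-methylbut-3-en-2-yl)chroman-4-one | C=CC(C)(C)c1c(OCOC)cc2c(c1OCOC)C(=O)[C@H](O)[C@@H](c1ccc(OCOC)c(OC)c1)O2 | intermediate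
15 | (2R,3R)-3,5,7-trihydroxy-2-(4-hydroxy-3-methoxyphenyl)-6-(2-methylbut-3-en-2-yl)chroman-4-one | C=CC(C)(C)c1c(O)cc2c(c1O)C(=O)[C@H](O)[C@@H](c1ccc(O)c(OC)c1)O2 | target

**Count**
Total steps: 9. Longest linear sequence: 7 (steps 1, 2, 3, 4, 7, 8, 9).

**Steps most likely to fail**

Step 7. The insertion into the electron-rich, 5-alkoxy-substituted chromone could be slow, protodeboronation could consume the boronic acid, or the enantioface discrimination could be insufficient. The fallback would give up catalyst control of C2 in favour of a resolution. From 7 and 10, an achiral cationic catalyst of divalent palladium [Pd(OCOCF3)2, 2,2′-bipyridine, aqueous dioxane] should give the racemic flavanone F1. Kinetic resolution by asymmetric transfer hydrogenation, a reaction known for racemic flavanones [RuCl(p-cymene)((R,R)-TsDPEN), HCO2H/Et3N], should reduce the 2R enantiomer to the cis-flavan-4-ol F2 and leave the 2S ketone, which is 11, where the route is rejoined.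

Step 8. The enolate could open ring C by β-elimination of O1 before it is silylated (erosion of C2), the facial selectivity of the epoxidation could be incomplete, or the vinyl group could be oxidised. The fallback would form the enol silane without any base. Aryl bromide 9 would be converted (n-BuLi, THF, –78 °C; then ZnCl2) into the arylzinc chloride F3. This would be added to 7 with [RhCl(C2H4)2]2/(S)-binap and TMSCl in THF at 20 °C, the asymmetric 1,4-addition known for 4-quinolones and 2,3-dihydro-4-pyridones, in which the enolate is silylated as it forms. This sets out from 7 and 9 and comes back to the route at 12.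

Step 3. The dienone could undergo a Cope shift to C8 (para product), the prenyl group could be lost thermally, or the ortho-(1,1-dimethylallyl)phenol could rearrange or cyclise further on prolonged heating. The fallback would replace the sigmatropic shift by a cross-coupling. From 2, iodination ortho to the free 5-OH (benzyltrimethylammonium dichloroiodate, CaCO3, CH2Cl2/MeOH) should give the 6-iodochromone F4, and NaH/MOMCl its bis-MOM ether F5. A ligand-controlled, γ-selective Suzuki–Miyaura coupling of F5 with commercial 3-methylbut-2-enylboronic acid pinacol ester (Pd(OAc)2, bulky biaryl dialkylphosphine, K3PO4, THF/H2O) should then deliver the tertiary allyl group and rejoin the route at 7.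

**Further compounds**
F1 | step 7 | racemic 5,7-bis(methoxymethoxy)-2-[3-methoxy-4-(methoxymethoxy)phenyl]-6-(2-methylbut-3-en-2-yl)chroman-4-one | C=CC(C)(C)c1c(OCOC)cc2c(c1OCOC)C(=O)CC(c1ccc(OCOC)c(OC)c1)O2
F2 | step 7 | (2R,4R)-5,7-bis(methoxymethoxy)-2-[3-methoxy-4-(methoxymethoxy)phenyl]-6-(2-methylbut-3-en-2-yl)chroman-4-ol (2,4-cis) | C=CC(C)(C)c1c(OCOC)cc2c(c1OCOC)[C@H](O)C[C@H](c1ccc(OCOC)c(OC)c1)O2
F3 | step 8 | [3-methoxy-4-(methoxymethoxy)phenyl]zinc chloride | COCOc1ccc([Zn]Cl)cc1OC
F4 | step 3 | 5-hydroxy-6-iodo-7-(methoxymethoxy)-4H-chromen-4-one | O=c1ccoc2cc(OCOC)c(I)c(O)c12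
F5 | step 3 | 6-iodo-5,7-bis(methoxymethoxy)-4H-chromen-4-one | O=c1ccoc2cc(OCOC)c(I)c(OCOC)c12
A1 | direct plan | 1-[6-hydroxy-2,4-bis(methoxymethoxy)-3-(2-methylbut-3-en-2-yl)phenyl]ethanone | CC(=O)c1c(O)cc(OCOC)c(C(C)(C)C=C)c1OCOC
A2 | direct plan | 3-methoxy-4-(methoxymethoxy)benzaldehyde | COCOc1ccc(C=O)cc1OC
A3 | direct plan | (E)-1-[6-hydroxy-2,4-bis(methoxymethoxy)-3-(2-methylbut-3-en-2-yl)phenyl]-3-[3-methoxy-4-(methoxymethoxy)phenyl]prop-2-en-1-one | C=CC(C)(C)c1c(OCOC)cc(O)c(C(=O)/C=C/c2ccc(OCOC)c(OC)c2)c1OCOC
A4 | direct plan | [6-hydroxy-2,4-bis(methoxymethoxy)-3-(2-methylbut-3-en-2-yl)phenyl]{(2R,3S)-3-[3-methoxy-4-(methoxymethoxy)phenyl]oxiran-2-yl}methanone | C=CC(C)(C)c1c(OCOC)cc(O)c(C(=O)[C@@H]2O[C@H]2c3ccc(OCOC)c(OC)c3)c1OCOC
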